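Ring B has oxygen on C1, C3 and C5, the pattern of a folded triketide, with the ring A ether on C1 and the ring C ether on C4. The ring is therefore closed from an open chain instead of being arylated: one Claisen condensation joins ring carbon C4, which already bears the ring C oxygen, to C3, and enolisation delivers the arene with both hindered ethers in place. The precursor is a methyl (E)-hex-2-enoate carrying the ring A aryloxy group on chain C3, a ketone on chain C5 and the ring C aryloxy group on chain C6. Rings D to H follow by copper-mediated ether couplings; all methyl ethers are cleaved last.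

Key step: step 7

Remark: the target has no stereocentre; rings are lettered A to H from the 2,4,6-trihydroxyphenoxy end, ring B atoms are numbered from the carbon that bears the ring A oxygen, and every hydroxyl not made in step 7 travels as a methyl ether.

Step 1
Reactants: 1 2,4,6-trimethoxyphenol; 2 methyl but-2-ynoate
Product: 3 methyl (E)-3-(2,4,6-trimethoxyphenoxy)but-2-enoate
Conditions: K2CO3 (0.2 equiv), DMF, 80 °C, Ar
Reagents that add atoms: none
Why: Base-catalysed oxa-Michael addition of the phenoxide to the ynoate (directly or through the allenoate) gives the 3-aryloxy crotonate, and reversible addition should settle on the (E)-isomer with the aryloxy group trans to the ester, as for 3-alkoxycrotonates.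

Step 2
Reactants: 4 2,3,4-trimethoxyphenol
Product: 5 2-hydroxy-3,4,5-trimethoxybenzaldehyde
Conditions: MgCl2, Et3N, (CH2O)n, MeCN, reflux; then aq. HCl
Reagents that add atoms: paraformaldehyde (formaldehyde), C=O
Why: Magnesium phenoxide ortho-formylation places the formyl group only ortho to the hydroxyl, C6 being the one free ortho position, and a second formaldehyde accepts the hydride.

Step 3
Reactants: 5 2-hydroxy-3,4,5-trimethoxybenzaldehyde
Product: 6 2-(benzyloxy)-3,4,5-trimethoxybenzaldehyde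
Conditions: BnBr, K2CO3, DMF, rt
Reagents that add atoms: benzyl bromide, BrCc1ccccc1
Why: Williamson etherification of the single phenol.

Step 4
Reactants: 6 2-(benzyloxy)-3,4,5-trimethoxybenzaldehyde
Product: 8 2-(benzyloxy)-3,4,5-trimethoxyphenol, via aryl formate 7 (not isolated)
Conditions: mCPBA, CH2Cl2, 0 °C to rt; then K2CO3 (cat.), MeOH, rt
Reagents that add atoms: mCPBA (3-chloroperbenzoic acid), OOC(=O)c1cccc(Cl)c1
Why: Baeyer–Villiger oxidation of an electron-rich benzaldehyde goes by aryl migration to the formate, which methanolysis turns into the phenol on the carbon next to the ring H atom.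

Step 5
Reactants: 8 2-(benzyloxy)-3,4,5-trimethoxyphenol; 9 2-chloro-N-methoxy-N-methylacetamide
Product: 10 2-[2-(benzyloxy)-3,4,5-trimethoxyphenoxy]-N-methoxy-N-methylacetamide
Conditions: K2CO3, KI (cat.), DMF, 60 °C
Reagents that add atoms: none
Why: Williamson alkylation of the phenoxide by an alpha-chloro amide gives the aryloxyacetic Weinreb amide directly.

Step 6
Reactants: 3 methyl (E)-3-(2,4,6-trimethoxyphenoxy)but-2-enoate; 10 2-[2-(benzyloxy)-3,4,5-trimethoxyphenoxy]-N-methoxy-N-methylacetamide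
Product: 13 methyl (E)-6-[2-(benzyloxy)-3,4,5-trimethoxyphenoxy]-5-oxo-3-(2,4,6-trimethoxyphenoxy)hex-2-enoate, via lithium dienolate 11 (not isolated), via tetrahedral lithium adduct 12 (not isolated)
Conditions: LDA (1.1 equiv), THF, −78 °C; then 10, −78 to −40 °C; AcOH
Reagents that add atoms: none
Why: Gamma-acylation of a 3-oxy-crotonate lithium dienolate by a Weinreb amide (vinylogous Claisen acylation): the methyl group cis to the ester is deprotonated, the dienolate reacts at its gamma carbon, and the chelated adduct 12 prevents a second addition until the quench.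

Step 7
Reactants: 13 methyl (E)-6-[2-(benzyloxy)-3,4,5-trimethoxyphenoxy]-5-oxo-3-(2,4,6-trimethoxyphenoxy)hex-2-enoate
Product: 15 2-[2-(benzyloxy)-3,4,5-trimethoxyphenoxy]-5-(2,4,6-trimethoxyphenoxy)benzene-1,3-diol, via cyclohexenedione 14 (not isolated)
Conditions: KOtBu (3.5 equiv), tBuOH–THF, degassed, 0 to 50 °C, Ar; then 1 M HCl
Reagents that add atoms: none
Why: Proposed new method: tert-butoxide equilibrates the enolates of 13, and the C6 enolate, whose protons are acidified by the C5 ketone and the ring C ether oxygen, adds to the C1 ester carbonyl, expels methoxide to give dione 14 and, after two enolisations, rests as the bis-phenoxide of 15 until the acid work-up. The closest known reactions are the base-mediated Claisen (Dieckmann-type) cyclisation of 3,5-dioxohexanoates and longer poly-beta-keto esters to phloroglucinols and the cyclisation of 3-alkoxy-5-oxohex-2-enoates, which normally ends at the 2-pyranone; closure of a 3-aryloxy enoate on carbon is the untested part. Ring B closes in a 6-(enolendo)-exo-trig mode by forming its C3–C4 bond, and no stereocentre results because the one in 14 is erased on aromatisation. The step needs C-acylation to win over O-acylation: the (E)-enoate (or its isomer, which equilibrates through the C4 enolate) places the ester beside the chain, lactonisation to the 4-aryloxy-2-pyranone releases methoxide that can reopen it, and aromatisation to the phenoxide is not reversible. tert-Butoxide is preferred to methoxide because it is too bulky to add to C3 and expel the ring A aryloxide or to cleave the C4–C5 bond by retro-Claisen attack, while the methoxide set free is quenched by the acidic product.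

Step 8
Reactants: 15 2-[2-(benzyloxy)-3,4,5-trimethoxyphenoxy]-5-(2,4,6-trimethoxyphenoxy)benzene-1,3-diol
Product: 16 2-(benzyloxy)-1-[2,6-dimethoxy-4-(2,4,6-trimethoxyphenoxy)phenoxy]-3,4,5-trimethoxybenzene
Conditions: Me2SO4, K2CO3, acetone, reflux
Reagents that add atoms: dimethyl sulfate, COS(=O)(=O)OC
Why: Williamson O-methylation; the hard electrophile dimethyl sulfate with carbonate in acetone favours O- over C-alkylation of the electron-rich resorcinol ring.

Step 9
Reactants: 16 2-(benzyloxy)-1-[2,6-dimethoxy-4-(2,4,6-trimethoxyphenoxy)phenoxy]-3,4,5-trimethoxybenzene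
Product: 17 6-[2,6-dimethoxy-4-(2,4,6-trimethoxyphenoxy)phenoxy]-2,3,4-trimethoxyphenol
Conditions: H2 (1 atm), 10% Pd/C, EtOAc–MeOH, rt
Reagents that add atoms: none
Why: Catalytic hydrogenolysis removes the benzyl ether and frees the ring C hydroxyl that will carry ring D; methyl and diaryl ethers are inert.

Step 10
Reactants: 18 3,4,5-trimethoxybenzaldehyde
Product: 19 2-iodo-3,4,5-trimethoxybenzaldehyde
Conditions: I2, AgOCOCF3, CH2Cl2, rt
Reagents that add atoms: iodine, II
Why: Silver-assisted electrophilic aromatic iodination; C2 and C6 are equivalent and the only free positions.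

Step 11
Reactants: 20 4-bromo-2,6-dimethoxyphenol; 19 2-iodo-3,4,5-trimethoxybenzaldehyde
Product: 21 2-(4-bromo-2,6-dimethoxyphenoxy)-3,4,5-trimethoxybenzaldehyde
Conditions: CuI (20 mol%), picolinic acid (40 mol%), K3PO4, DMSO, 80 °C
Reagents that add atoms: none
Why: Ullmann diaryl ether synthesis in which the iodide flanked by the formyl group (carbonyl-assisted, and C–I faster than C–Br) reacts first, so the ring D bromide is kept for step 17.

Step 12
Reactants: 22 3,4,5-trimethoxyphenol; 19 2-iodo-3,4,5-trimethoxybenzaldehyde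
Product: 23 3,4,5-trimethoxy-2-(3,4,5-trimethoxyphenoxy)benzaldehyde
Conditions: CuI (10 mol%), picolinic acid (20 mol%), K3PO4, DMSO, 80 °C
Reagents that add atoms: none
Why: Ullmann diaryl ether synthesis of an unhindered phenol (ring H) on the formyl-activated iodide (ring G).

Step 13
Reactants: 23 3,4,5-trimethoxy-2-(3,4,5-trimethoxyphenoxy)benzaldehyde
Product: 25 3,4,5-trimethoxy-2-(3,4,5-trimethoxyphenoxy)phenol, via aryl formate 24 (not isolated)
Conditions: mCPBA, CH2Cl2, 0 °C to rt; then K2CO3 (cat.), MeOH, rt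
Reagents that add atoms: mCPBA (3-chloroperbenzoic acid), OOC(=O)c1cccc(Cl)c1
Why: Baeyer–Villiger oxidation with aryl migration, then formate methanolysis, turns the formyl carbon of ring G into the phenol that will bind ring F.

Step 14
Reactants: 26 4-bromo-2-methoxyphenol
Product: 27 4-bromo-2-iodo-6-methoxyphenol
Conditions: NIS, TsOH (cat.), MeCN, rt
Reagents that add atoms: N-iodosuccinimide, O=C1CCC(=O)N1I
Why: Electrophilic aromatic iodination is directed by the hydroxyl to its one free ortho position, the para position being blocked by bromine.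

Step 15
Reactants: 27 4-bromo-2-iodo-6-methoxyphenol
Product: 28 5-bromo-1-iodo-2,3-dimethoxybenzene
Conditions: MeI, K2CO3, acetone, reflux
Reagents that add atoms: iodomethane, CI
Why: Williamson O-methylation of the phenol.

Step 16
Reactants: 25 3,4,5-trimethoxy-2-(3,4,5-trimethoxyphenoxy)phenol; 28 5-bromo-1-iodo-2,3-dimethoxybenzene
Product: 29 1-(5-bromo-2,3-dimethoxyphenoxy)-3,4,5-trimethoxy-2-(3,4,5-trimethoxyphenoxy)benzene
Conditions: CuI (10 mol%), N,N-dimethylglycine (30 mol%), Cs2CO3, 1,4-dioxane, 90 °C, 28 in excess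
Reagents that add atoms: none
Why: Ullmann diaryl ether synthesis at a temperature where the aryl iodide couples and the aryl bromide does not, which leaves the ring F bromide for step 19.

Step 17
Reactants: 17 6-[2,6-dimethoxy-4-(2,4,6-trimethoxyphenoxy)phenoxy]-2,3,4-trimethoxyphenol; 21 2-(4-bromo-2,6-dimethoxyphenoxy)-3,4,5-trimethoxybenzaldehyde
Product: 30 2-(4-{6-[2,6-dimethoxy-4-(2,4,6-trimethoxyphenoxy)phenoxy]-2,3,4-trimethoxyphenoxy}-2,6-dimethoxyphenoxy)-3,4,5-trimethoxybenzaldehyde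
Conditions: CuI (20 mol%), picolinic acid (40 mol%), K3PO4, DMSO, 100 °C
Reagents that add atoms: none
Why: Ullmann diaryl ether synthesis in its favourable polarity, a doubly flanked phenol (ring C) on an aryl bromide with two free ortho positions (ring D).

Step 18
Reactants: 30 the rings A to E aldehyde
Product: 32 2-(4-{6-[2,6-dimethoxy-4-(2,4,6-trimethoxyphenoxy)phenoxy]-2,3,4-trimethoxyphenoxy}-2,6-dimethoxyphenoxy)-3,4,5-trimethoxyphenol, via aryl formate 31 (not isolated)
Conditions: mCPBA, CH2Cl2, 0 °C; then K2CO3 (cat.), MeOH, rt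
Reagents that add atoms: mCPBA (3-chloroperbenzoic acid), OOC(=O)c1cccc(Cl)c1
Why: Baeyer–Villiger oxidation of the ortho-aryloxy benzaldehyde, faster than peracid attack on the methoxylated rings at 0 °C, then formate methanolysis, gives the ring E phenol.

Step 19
Reactants: 32 the rings A to E phenol; 29 1-(5-bromo-2,3-dimethoxyphenoxy)-3,4,5-trimethoxy-2-(3,4,5-trimethoxyphenoxy)benzene
Product: 33 henicosa-O-methyl ether of the target (rings A to H, all 21 hydroxyls as OMe)
Conditions: CuI (20 mol%), N,N-dimethylglycine (60 mol%), Cs2CO3, 1,4-dioxane, 110 °C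
Reagents that add atoms: none
Why: Ullmann diaryl ether synthesis between a phenol with one ortho substituent (ring E) and an aryl bromide with none (ring F).

Step 20
Reactants: 33 henicosa-O-methyl ether of the target
Product: 34 the target, CNP0309601.0
Conditions: BBr3 (excess), CH2Cl2, −78 °C to rt, Ar; then MeOH, H2O
Reagents that add atoms: none
Why: Lewis-acid ether cleavage: BBr3 binds each methoxy oxygen and bromide removes the methyl group, while the seven diaryl ether bonds offer no alkyl carbon to attack and stay intact.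

Compound list

1 | 2,4,6-trimethoxyphenol | COc1cc(OC)c(O)c(OC)c1 | starting material
2 | methyl but-2-ynoate | CC#CC(=O)OC | starting material
3 | methyl (E)-3-(2,4,6-trimethoxyphenoxy)but-2-enoate | COC(=O)/C=C(/Oc1c(OC)cc(OC)cc1OC)C | intermediate
4 | 2,3,4-trimethoxyphenol | COc1ccc(O)c(OC)c1OC | starting material
5 | 2-hydroxy-3,4,5-trimethoxybenzaldehyde | COc1cc(C=O)c(O)c(OC)c1OC | intermediate
6 | 2-(benzyloxy)-3,4,5-trimethoxybenzaldehyde | COc1cc(C=O)c(OCc2ccccc2)c(OC)c1OC | intermediate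
7 | 2-(benzyloxy)-3,4,5-trimethoxyphenyl formate | COc1cc(OC=O)c(OCc2ccccc2)c(OC)c1OC | intermediate
8 | 2-(benzyloxy)-3,4,5-trimethoxyphenol | COc1cc(O)c(OCc2ccccc2)c(OC)c1OC | intermediate
9 | 2-chloro-N-methoxy-N-methylacetamide | CON(C)C(=O)CCl | starting material
10 | 2-[2-(benzyloxy)-3,4,5-trimethoxyphenoxy]-N-methoxy-N-methylacetamide | CON(C)C(=O)COc1cc(OC)c(OC)c(OC)c1OCc1ccccc1 | intermediate
11 | lithium 1-methoxy-3-(2,4,6-trimethoxyphenoxy)buta-1,3-dien-1-olate | [Li+].[O-]C(OC)=CC(=C)Oc1c(OC)cc(OC)cc1OC | intermediate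
12 | lithium alkoxide adduct of 11 to the amide carbonyl of 10 (racemic) | COC(=O)/C=C(/Oc1c(OC)cc(OC)cc1OC)CC([O-])(COc1cc(OC)c(OC)c(OC)c1OCc1ccccc1)N(C)OC.[Li+] | intermediate
13 | methyl (E)-6-[2-(benzyloxy)-3,4,5-trimethoxyphenoxy]-5-oxo-3-(2,4,6-trimethoxyphenoxy)hex-2-enoate | COC(=O)/C=C(/Oc1c(OC)cc(OC)cc1OC)CC(=O)COc1cc(OC)c(OC)c(OC)c1OCc1ccccc1 | intermediate
14 | 2-[2-(benzyloxy)-3,4,5-trimethoxyphenoxy]-5-(2,4,6-trimethoxyphenoxy)cyclohex-4-ene-1,3-dione (racemic) | O=C1CC(Oc2c(OC)cc(OC)cc2OC)=CC(=O)C1Oc1cc(OC)c(OC)c(OC)c1OCc1ccccc1 | intermediate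
15 | 2-[2-(benzyloxy)-3,4,5-trimethoxyphenoxy]-5-(2,4,6-trimethoxyphenoxy)benzene-1,3-diol | Oc1cc(Oc2c(OC)cc(OC)cc2OC)cc(O)c1Oc1cc(OC)c(OC)c(OC)c1OCc1ccccc1 | intermediate
16 | 2-(benzyloxy)-1-[2,6-dimethoxy-4-(2,4,6-trimethoxyphenoxy)phenoxy]-3,4,5-trimethoxybenzene | COc1cc(Oc2c(OC)cc(OC)cc2OC)cc(OC)c1Oc1cc(OC)c(OC)c(OC)c1OCc1ccccc1 | intermediate
17 | 6-[2,6-dimethoxy-4-(2,4,6-trimethoxyphenoxy)phenoxy]-2,3,4-trimethoxyphenol | COc1cc(Oc2c(OC)cc(OC)cc2OC)cc(OC)c1Oc1cc(OC)c(OC)c(OC)c1O | intermediate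
18 | 3,4,5-trimethoxybenzaldehyde | COc1cc(C=O)cc(OC)c1OC | starting material
19 | 2-iodo-3,4,5-trimethoxybenzaldehyde | COc1cc(C=O)c(I)c(OC)c1OC | intermediate
20 | 4-bromo-2,6-dimethoxyphenol | COc1cc(Br)cc(OC)c1O | starting material
21 | 2-(4-bromo-2,6-dimethoxyphenoxy)-3,4,5-trimethoxybenzaldehyde | COc1cc(Br)cc(OC)c1Oc1c(C=O)cc(OC)c(OC)c1OC | intermediate
22 | 3,4,5-trimethoxyphenol | COc1cc(O)cc(OC)c1OC | starting material
23 | 3,4,5-trimethoxy-2-(3,4,5-trimethoxyphenoxy)benzaldehyde | COc1cc(Oc2c(C=O)cc(OC)c(OC)c2OC)cc(OC)c1OC | intermediate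
24 | 3,4,5-trimethoxy-2-(3,4,5-trimethoxyphenoxy)phenyl formate | COc1cc(Oc2c(OC=O)cc(OC)c(OC)c2OC)cc(OC)c1OC | intermediate
25 | 3,4,5-trimethoxy-2-(3,4,5-trimethoxyphenoxy)phenol | COc1cc(Oc2c(O)cc(OC)c(OC)c2OC)cc(OC)c1OC | intermediate
26 | 4-bromo-2-methoxyphenol | COc1cc(Br)ccc1O | starting material
27 | 4-bromo-2-iodo-6-methoxyphenol | COc1cc(Br)cc(I)c1O | intermediate
28 | 5-bromo-1-iodo-2,3-dimethoxybenzene | COc1cc(Br)cc(I)c1OC | intermediate
29 | 1-(5-bromo-2,3-dimethoxyphenoxy)-3,4,5-trimethoxy-2-(3,4,5-trimethoxyphenoxy)benzene | COc1cc(Br)cc(Oc2cc(OC)c(OC)c(OC)c2Oc2cc(OC)c(OC)c(OC)c2)c1OC | intermediate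
30 | 2-(4-{6-[2,6-dimethoxy-4-(2,4,6-trimethoxyphenoxy)phenoxy]-2,3,4-trimethoxyphenoxy}-2,6-dimethoxyphenoxy)-3,4,5-trimethoxybenzaldehyde | COc1cc(OC)c(Oc2cc(OC)c(Oc3cc(OC)c(OC)c(OC)c3Oc3cc(OC)c(Oc4c(C=O)cc(OC)c(OC)c4OC)c(OC)c3)c(OC)c2)c(OC)c1 | intermediate
31 | 2-(4-{6-[2,6-dimethoxy-4-(2,4,6-trimethoxyphenoxy)phenoxy]-2,3,4-trimethoxyphenoxy}-2,6-dimethoxyphenoxy)-3,4,5-trimethoxyphenyl formate | COc1cc(OC)c(Oc2cc(OC)c(Oc3cc(OC)c(OC)c(OC)c3Oc3cc(OC)c(Oc4c(OC=O)cc(OC)c(OC)c4OC)c(OC)c3)c(OC)c2)c(OC)c1 | intermediate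
32 | 2-(4-{6-[2,6-dimethoxy-4-(2,4,6-trimethoxyphenoxy)phenoxy]-2,3,4-trimethoxyphenoxy}-2,6-dimethoxyphenoxy)-3,4,5-trimethoxyphenol | COc1cc(OC)c(Oc2cc(OC)c(Oc3cc(OC)c(OC)c(OC)c3Oc3cc(OC)c(Oc4c(O)cc(OC)c(OC)c4OC)c(OC)c3)c(OC)c2)c(OC)c1 | intermediate
33 | henicosa-O-methyl ether of the target (octaphenyl heptaether, rings A to H, 21 OMe) | COc1cc(OC)c(Oc2cc(OC)c(Oc3cc(OC)c(OC)c(OC)c3Oc3cc(OC)c(Oc4c(Oc5cc(OC)c(OC)c(Oc6cc(OC)c(OC)c(OC)c6Oc6cc(OC)c(OC)c(OC)c6)c5)cc(OC)c(OC)c4OC)c(OC)c3)c(OC)c2)c(OC)c1 | intermediate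
34 | CNP0309601.0, octaphenyl heptaether with 21 free hydroxyls (rings A to H) | Oc1cc(O)c(Oc2cc(O)c(Oc3cc(O)c(O)c(O)c3Oc3cc(O)c(Oc4c(Oc5cc(O)c(O)c(Oc6cc(O)c(O)c(O)c6Oc6cc(O)c(O)c(O)c6)c5)cc(O)c(O)c4O)c(O)c3)c(O)c2)c(O)c1 | target

Total step count: 20. Longest linear sequence: 12 steps (from 4 through steps 2 to 9 and 17 to 20).

Steps most likely to fail

Step 7. The enolate oxygen on C5 may acylate faster than carbon C6 and the resulting 2-pyranone may not reopen, or base may expel the ring A aryloxide from C3, so that ring B never closes on carbon. The fallback uses only known couplings, sets out from 1 and comes back at 17. Ullmann coupling of 1 with commercial 4-bromo-2,6-dimethoxybenzaldehyde (CuI, picolinic acid, K3PO4, DMSO) should give 2,6-dimethoxy-4-(2,4,6-trimethoxyphenoxy)benzaldehyde F1. Baeyer–Villiger oxidation with mCPBA gives 2,6-dimethoxy-4-(2,4,6-trimethoxyphenoxy)phenyl formate F2, which K2CO3 in MeOH cleaves to 2,6-dimethoxy-4-(2,4,6-trimethoxyphenoxy)phenol F3. Rieche formylation of commercial 5-bromo-1,2,3-trimethoxybenzene (Cl2CHOMe, TiCl4, CH2Cl2, 0 °C) gives 6-bromo-2,3,4-trimethoxybenzaldehyde F4. Its formyl-activated bromide couples with F3 under the same copper conditions to 6-[2,6-dimethoxy-4-(2,4,6-trimethoxyphenoxy)phenoxy]-2,3,4-trimethoxybenzaldehyde F5. A second Baeyer–Villiger oxidation gives 6-[2,6-dimethoxy-4-(2,4,6-trimethoxyphenoxy)phenoxy]-2,3,4-trimethoxyphenyl formate F6, and its methanolysis gives 17.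

Step 11. Carbon–oxygen bond formation between two doubly flanked carbons may be slower than reduction of the iodide or than attack of the copper phenoxide on the bromide of a second molecule, which would give oligomers. The fallback sets out from 20 and comes back at 21. Carboxylate-directed (Hurtley-type) coupling of 20 with commercial 2-bromo-3,4,5-trimethoxybenzoic acid (Cu powder, Cu2O, K2CO3, DMF, 120 °C) delivers copper only to the bromide beside the carboxylate and leaves the ring D bromide alone; it should give 2-(4-bromo-2,6-dimethoxyphenoxy)-3,4,5-trimethoxybenzoic acid F7. Reduction with BH3·THF gives [2-(4-bromo-2,6-dimethoxyphenoxy)-3,4,5-trimethoxyphenyl]methanol F8, and MnO2 in CH2Cl2 oxidises it to 21.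

Step 20. Cleavage of 21 methyl ethers may stop short, and the free polyphenol may be oxidised by air while it is separated from partly methylated material. The fallback sets out from 33 and comes back at 34. After the BBr3 treatment the crude product is acetylated at once (Ac2O, pyridine, DMAP) to the henicosaacetate of 34 F9, which is stable to air and can be purified on silica, with incompletely demethylated acetates separated and recycled. Acid-catalysed methanolysis (HCl in MeOH, Ar, rt) then releases 34 without exposure to base.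

Further compounds

F1 | step 7 | 2,6-dimethoxy-4-(2,4,6-trimethoxyphenoxy)benzaldehyde | COc1cc(OC)c(Oc2cc(OC)c(C=O)c(OC)c2)c(OC)c1
F2 | step 7 | 2,6-dimethoxy-4-(2,4,6-trimethoxyphenoxy)phenyl formate | COc1cc(OC)c(Oc2cc(OC)c(OC=O)c(OC)c2)c(OC)c1
F3 | step 7 | 2,6-dimethoxy-4-(2,4,6-trimethoxyphenoxy)phenol | COc1cc(OC)c(Oc2cc(OC)c(O)c(OC)c2)c(OC)c1
F4 | step 7 | 6-bromo-2,3,4-trimethoxybenzaldehyde | COc1cc(Br)c(C=O)c(OC)c1OC
F5 | step 7 | 6-[2,6-dimethoxy-4-(2,4,6-trimethoxyphenoxy)phenoxy]-2,3,4-trimethoxybenzaldehyde | COc1cc(OC)c(Oc2cc(OC)c(Oc3cc(OC)c(OC)c(OC)c3C=O)c(OC)c2)c(OC)c1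
F6 | step 7 | 6-[2,6-dimethoxy-4-(2,4,6-trimethoxyphenoxy)phenoxy]-2,3,4-trimethoxyphenyl formate | COc1cc(OC)c(Oc2cc(OC)c(Oc3cc(OC)c(OC)c(OC)c3OC=O)c(OC)c2)c(OC)c1
F7 | step 11 | 2-(4-bromo-2,6-dimethoxyphenoxy)-3,4,5-trimethoxybenzoic acid | COc1cc(Br)cc(OC)c1Oc1c(C(=O)O)cc(OC)c(OC)c1OC
F8 | step 11 | [2-(4-bromo-2,6-dimethoxyphenoxy)-3,4,5-trimethoxyphenyl]methanol | COc1cc(Br)cc(OC)c1Oc1c(CO)cc(OC)c(OC)c1OC
F9 | step 20 | henicosaacetate of 34 | CC(=O)Oc1cc(OC(C)=O)c(Oc2cc(OC(C)=O)c(Oc3cc(OC(C)=O)c(OC(C)=O)c(OC(C)=O)c3Oc3cc(OC(C)=O)c(Oc4c(Oc5cc(OC(C)=O)c(OC(C)=O)c(Oc6cc(OC(C)=O)c(OC(C)=O)c(OC(C)=O)c6Oc6cc(OC(C)=O)c(OC(C)=O)c(OC(C)=O)c6)c5)cc(OC(C)=O)c(OC(C)=O)c4OC(C)=O)c(OC(C)=O)c3)c(OC(C)=O)c2)c(OC(C)=O)c1
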